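The carbocycle (C5–C10) is cut at C7–C8, C5–C6 and C9–C10. Its all-trans C5–C8 sequence of carbon, oxygen, carbon and oxygen substituents is read as enal β-carbon, nitro carbon, nitroalkene β-carbon and α-oxy aldehyde carbon. One amine-catalysed Michael/Michael/aldol condensation of siloxyacetaldehyde 8, silyl nitroenyne 4 and dienal 7, run in one flask, builds the ring, three skeletal bonds and four stereocentres of cyclohexenecarbaldehyde 10. The nitro group later becomes O6, the alkyne the methylene lactone (C11–C13, with CO as C12), the isopropenyl group the acrolein, and the enal the handle for quaternary C10. The precursors are three small achiral components, bought or one step from commercial materials.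

Key step: step 3

Remark (numbering): positions are numbered as in the target (ring C5–C10, C14 on C10, vinyl C1/C2, lactone C11–C13, acrolein C3/C4/C15). β is the face of C14 and α the opposite face. The target is 5R,6R,7R,8S,10R (H5 α, H6 β, H7 α, H8 β).

Remark (stereocontrol of the key step): a prolinol ether of one configuration screens the enamine carbon (C8) and the iminium β-carbon (C5) from the same side, which places the C7 and C5 substituents 1,3-trans. The 1,3-cis (all-trans) array of the target therefore needs the (S)-amine for the enamine step and the (R)-amine for the iminium step, and step 3 is run as a two-catalyst relay in one flask.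

Step 1
Reactants: 1 3-(trimethylsilyl)prop-2-ynal; 2 nitromethane
Product: 4 (E)-trimethyl(4-nitrobut-3-en-1-yn-1-yl)silane, via nitro alcohol 3 (not isolated)
Conditions: MeNO2, t-BuOK (cat.), THF/t-BuOH, 0 °C; then (CF3CO)2O, Et3N, CH2Cl2, −15 °C
Reagents that add atoms: none
Why: Henry addition of nitromethane to the ynal and E1cB loss of trifluoroacetate from the activated nitro alcohol should give the conjugated (E)-nitroalkene, the thermodynamic isomer, with no stereocentre left.

Step 2
Reactants: 5 methacrolein; 6 (triphenylphosphoranylidene)acetaldehyde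
Product: 7 (E)-4-methylpenta-2,4-dienal
Conditions: PhMe, 80 °C
Reagents that add atoms: none
Why: Wittig olefination with the stabilised formyl ylide should give the (E)-enal, and the dienal formed is less electrophilic than methacrolein, which limits a second homologation.

Step 3
Reactants: 8 (tert-butyldimethylsilyloxy)acetaldehyde; 4 (E)-trimethyl(4-nitrobut-3-en-1-yn-1-yl)silane; 7 (E)-4-methylpenta-2,4-dienal
Product: 10 (3S,4S,5R,6S)-3-(tert-butyldimethylsilyloxy)-5-nitro-6-(prop-1-en-2-yl)-4-[(trimethylsilyl)ethynyl]cyclohex-1-ene-1-carbaldehyde (all-trans), via syn-nitroaldehyde 9 (not isolated)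
Conditions: (S)-α,α-diphenylprolinol trimethylsilyl ether (2 mol%), 4-nitrophenol (5 mol%), PhMe, 0 °C → rt until 4 is consumed; then 7, (R)-α,α-diphenylprolinol trimethylsilyl ether (20 mol%), PhCO2H (20 mol%), 0 °C → rt
Reagents that add atoms: none
Why: The (S)-amine turns 8 into an (E)-enamine that adds to the nitroalkene carbon of 4 (C7–C8) to give 9; once 4 is consumed the (R)-amine, now in large excess, converts 7 into its iminium ion, the nitronate of 9 adds at the β-carbon (C5–C6), and the enamine so formed closes onto the C9 aldehyde and loses water while still amine-bound (C9=C10). The closest known reaction is the amine-catalysed Michael/Michael/aldol-condensation cascade of an aldehyde, a nitroalkene and an enal, and enamine additions to silyl-capped nitroenynes, enamine additions of α-oxy aldehydes and nitroalkane additions to dienal iminium ions are each known separately. The carbocycle closes by a 6-(enolexo)-exo-trig aldol addition. C8 and C7 are set by the (S)-amine, whose diaryl(siloxy)methyl group blocks one enamine face and whose synclinal transition state gives the syn adduct; C5 is set by the (R)-amine, which blocks the opposite face of the iminium ion; C6 is left to equilibrate through its nitronate to the position trans to both neighbours. The step needs the cis-1,3 relation of the C7 and C5 substituents, which the change of catalyst hand between the two Michael steps secures, the small residue of (S)-amine being able to divert only a minor share into a separable C5 epimer. It also needs 1,4- and not 1,6-attack on 7 and enamine attack on 4 and not on 7, which should follow from the larger LUMO coefficient at the iminium β-carbon and from adding 7 only after 4 is used up.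

Step 4
Reactants: 10 all-trans cyclohexenecarbaldehyde
Product: 12 10β-formyl-10α-[1-(phenylsulfanyl)ethyl]-5β-isopropenyl-6α-nitro-7β-[(trimethylsilyl)ethynyl]-8α-(tert-butyldimethylsilyloxy)cyclohexane (both epimers at the sulfur-bearing carbon), via silyl enol ether 11 (not isolated)
Conditions: Et3SiH, RhCl(PPh3)3 (cat.), PhH, 50 °C; evaporate; then PhSCHClMe [from EtSPh, NCS, CH2Cl2, rt], ZnBr2 (cat.), CH2Cl2, −40 → 0 °C
Reagents that add atoms: 1-chloroethyl phenyl sulfide, CC(Cl)Sc1ccccc1 (made in the flask from ethyl phenyl sulfide, CCSc1ccccc1, and N-chlorosuccinimide, O=C1CCC(=O)N1Cl); triethylsilane, CC[SiH](CC)CC (its silyl group stays only in 11)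
Why: RhCl(PPh3)3-catalysed 1,4-hydrosilylation of the enal gives enol silane 11, whose ZnBr2-promoted phenylthioalkylation (a Mukaiyama-type alkylation by a thionium ion) should occur at C10 on the α-face, the equatorial trajectory anti to the C5 isopropenyl group and clear of the axial hydrogens at C6 and C8, so that C10 carries the formyl group axial (β), while the sulfur-bearing carbon forms as a mixture that step 5 erases.

Step 5
Reactants: 12 sulfide aldehyde
Product: 14 10β-formyl-10α-vinyl-5β-isopropenyl-6α-nitro-7β-[(trimethylsilyl)ethynyl]-8α-(tert-butyldimethylsilyloxy)cyclohexane, via sulfoxide 13 (not isolated)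
Conditions: mCPBA (1 equiv), CH2Cl2, −78 °C; then PhMe, 110 °C
Reagents that add atoms: none
Why: Sulfide oxidation at low temperature followed by thermal syn-elimination of benzenesulfenic acid (sulfoxide pyrolysis) can only run toward the methyl group because C10 is quaternary, so the vinyl group should form without change at any stereocentre.

Step 6
Reactants: 14 nitro vinyl aldehyde
Product: 15 10β-formyl-10α-vinyl-5β-isopropenyl-7β-ethynyl-8α-(tert-butyldimethylsilyloxy)cyclohexan-6-one
Conditions: NaOMe, MeOH, 0 °C; then aq. TiCl3, NH4OAc, 0 °C → rt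
Reagents that add atoms: water, O
Why: Reductive Nef reaction, in which methoxide forms the nitronate (and cleaves the alkynyl C–Si bond), TiCl3 reduces it to the imine and buffered water hydrolyses this to the ketone, while C5 and C7 already hold their equatorial, thermodynamically preferred positions and cannot be inverted by enolisation.

Step 7
Reactants: 15 keto aldehyde
Product: 16 10β-(hydroxymethyl)-10α-vinyl-5β-isopropenyl-7β-ethynyl-8α-(tert-butyldimethylsilyloxy)cyclohexan-6α-ol
Conditions: Me4NBH(OAc)3, MeCN/AcOH, −20 °C → rt
Reagents that add atoms: none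
Why: Triacetoxyborohydride reduces the aldehyde and, once bound to the axial C14 oxygen, should deliver hydride intramolecularly to the β-face of the C6 ketone (hydroxyl-directed reduction of the Saksena–Evans type), which sets C6 with the hydroxyl equatorial (α), whereas the hindered ketone is not reduced by the free reagent.

Step 8
Reactants: 16 diol
Product: 17 10β-(acetoxymethyl)-10α-vinyl-5β-isopropenyl-7β-ethynyl-8α-(tert-butyldimethylsilyloxy)cyclohexan-6α-ol
Conditions: AcCl, 2,4,6-collidine, CH2Cl2, −78 °C
Reagents that add atoms: acetyl chloride, CC(Cl)=O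
Why: Acylation with acetyl chloride and collidine at low temperature should distinguish the primary C14 hydroxyl from the secondary C6 hydroxyl, which lies between two branched carbons.

Step 9
Reactants: 17 hydroxy alkyne
Product: 18 14-acetoxy-8α-(tert-butyldimethylsilyloxy)elema-1,3,11(13)-trien-12,6α-olide
Conditions: PdCl2 (cat.), SnCl2 (cat.), PPh3, CO (7 atm), MeCN, 75 °C
Reagents that add atoms: carbon monoxide, [C-]#[O+]
Why: Palladium-catalysed cyclocarbonylation of a homopropargylic alcohol, in which the C6 alkoxycarbonyl–palladium species adds syn across the alkyne in a 5-exo-dig closure and protonolysis of the vinyl–palladium bond gives the α-methylene lactone, trans-fused because O6 and C11 are both equatorial, while silylated O8 cannot compete.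

Step 10
Reactants: 18 silyl ether lactone
Product: 19 14-acetoxy-8α-hydroxyelema-1,3,11(13)-trien-12,6α-olide
Conditions: HF·pyridine, pyridine/THF, 0 °C → rt
Reagents that add atoms: none
Why: Fluoride cleavage of the secondary silyl ether under buffered acidic conditions should spare the acetate and the methylene lactone and avoids an alkoxide that could open the lactone.

Step 11
Reactants: 20 ethyl 2-(hydroxymethyl)acrylate
Product: 21 ethyl 2-[(tert-butyldimethylsilyloxy)methyl]acrylate
Conditions: TBSCl, imidazole, CH2Cl2, 0 °C → rt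
Reagents that add atoms: tert-butyldimethylsilyl chloride, CC(C)(C)[Si](C)(C)Cl
Why: Imidazole-promoted silylation of the primary allylic alcohol masks the hydroxyl that would otherwise compete in the esterification of step 13.

Step 12
Reactants: 21 silylated ester
Product: 22 2-[(tert-butyldimethylsilyloxy)methyl]acrylic acid
Conditions: LiOH, THF/H2O, 0 °C; then 1 M HCl to pH 4
Reagents that add atoms: lithium hydroxide, [Li+].[OH-]
Why: Saponification of the ethyl ester at low temperature, the primary silyl ether being stable to cold aqueous base.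

Step 13
Reactants: 19 C8 alcohol; 22 silylated acrylic acid
Product: 23 14-acetoxy-8α-{2-[(tert-butyldimethylsilyloxy)methyl]acryloyloxy}elema-1,3,11(13)-trien-12,6α-olide
Conditions: 2,4,6-Cl3C6H2COCl, Et3N, THF, rt; then 19, DMAP, PhMe, rt
Reagents that add atoms: none
Why: Yamaguchi esterification through the mixed 2,4,6-trichlorobenzoic anhydride should acylate the hindered equatorial C8 hydroxyl faster than that hydroxyl can attack the lactone carbonyl.

Step 14
Reactants: 23 ester
Product: 25 14-acetoxy-8α-{2-[(tert-butyldimethylsilyloxy)methyl]acryloyloxy}-15-oxoelema-1,3,11(13)-trien-12,6α-olide, via allylic alcohol 24 (not isolated)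
Conditions: SeO2 (0.5 equiv), t-BuOOH, CH2Cl2, rt; then MnO2, CH2Cl2, rt
Reagents that add atoms: tert-butyl hydroperoxide, CC(C)(C)OO (oxygen passed on through SeO2, O=[Se]=O)
Why: Allylic oxidation with SeO2 (ene reaction then [2,3]-sigmatropic shift) should occur at the methyl group of the isopropenyl unit, the only electron-rich alkene with allylic hydrogen, since the vinyl group has none and the acrylate and methylene lactone are electron-poor, and MnO2 then takes allylic alcohol 24 on to the enal.

Step 15
Reactants: 25 silylated enal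
Product: 26 target, (5R,6R,7R,8S,10R)-14-acetoxy-8α-[2-(hydroxymethyl)acryloyloxy]-15-oxoelema-1,3,11(13)-trien-12,6α-olide
Conditions: HF·pyridine, pyridine/THF, 0 °C
Reagents that add atoms: none
Why: Buffered fluoride removes the primary silyl ether without touching the enal, the acetate, the acrylate or the lactone.

Compound list

1 | 3-(trimethylsilyl)prop-2-ynal | O=CC#C[Si](C)(C)C | starting material
2 | nitromethane | C[N+](=O)[O-] | starting material
3 | 1-nitro-4-(trimethylsilyl)but-3-yn-2-ol (racemic) | C[Si](C)(C)C#CC(O)C[N+](=O)[O-] | intermediate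
4 | (E)-trimethyl(4-nitrobut-3-en-1-yn-1-yl)silane | C[Si](C)(C)C#C/C=C/[N+](=O)[O-] | intermediate
5 | methacrolein | CC(=C)C=O | starting material
6 | (triphenylphosphoranylidene)acetaldehyde | O=CC=P(c1ccccc1)(c1ccccc1)c1ccccc1 | starting material
7 | (E)-4-methylpenta-2,4-dienal | CC(=C)/C=C/C=O | intermediate
8 | (tert-butyldimethylsilyloxy)acetaldehyde | O=CCO[Si](C)(C)C(C)(C)C | starting material
9 | (2R,3S)-2-(tert-butyldimethylsilyloxy)-3-(nitromethyl)-5-(trimethylsilyl)pent-4-ynal (syn) | O=C[C@H](O[Si](C)(C)C(C)(C)C)[C@@H](C#C[Si](C)(C)C)C[N+](=O)[O-] | intermediate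
10 | (3S,4S,5R,6S)-3-(tert-butyldimethylsilyloxy)-5-nitro-6-(prop-1-en-2-yl)-4-[(trimethylsilyl)ethynyl]cyclohex-1-ene-1-carbaldehyde (all-trans) | O=CC1=C[C@H](O[Si](C)(C)C(C)(C)C)[C@@H](C#C[Si](C)(C)C)[C@H]([N+](=O)[O-])[C@H]1C(C)=C | intermediate
11 | triethylsilyl enol ether (C10=C14) of the 9-hydro aldehyde, 8α-OTBS, 7β-silylethynyl, 6α-nitro, 5β-isopropenyl, enol ether geometry undefined | CC[Si](CC)(CC)OC=C1C[C@H](O[Si](C)(C)C(C)(C)C)[C@@H](C#C[Si](C)(C)C)[C@H]([N+](=O)[O-])[C@H]1C(C)=C | intermediate
12 | 10β-formyl-10α-[1-(phenylsulfanyl)ethyl]-5β-isopropenyl-6α-nitro-7β-[(trimethylsilyl)ethynyl]-8α-(tert-butyldimethylsilyloxy)cyclohexane, epimers at the sulfur-bearing carbon | CC(Sc1ccccc1)[C@]1(C=O)C[C@H](O[Si](C)(C)C(C)(C)C)[C@@H](C#C[Si](C)(C)C)[C@H]([N+](=O)[O-])[C@H]1C(C)=C | intermediate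
13 | sulfoxide of 12 (mixture of stereoisomers at sulfur and the adjacent carbon) | CC(S(=O)c1ccccc1)[C@]1(C=O)C[C@H](O[Si](C)(C)C(C)(C)C)[C@@H](C#C[Si](C)(C)C)[C@H]([N+](=O)[O-])[C@H]1C(C)=C | intermediate
14 | 10β-formyl-10α-vinyl-5β-isopropenyl-6α-nitro-7β-[(trimethylsilyl)ethynyl]-8α-(tert-butyldimethylsilyloxy)cyclohexane | C=C[C@]1(C=O)C[C@H](O[Si](C)(C)C(C)(C)C)[C@@H](C#C[Si](C)(C)C)[C@H]([N+](=O)[O-])[C@H]1C(C)=C | intermediate
15 | 10β-formyl-10α-vinyl-5β-isopropenyl-7β-ethynyl-8α-(tert-butyldimethylsilyloxy)cyclohexan-6-one | C=C[C@]1(C=O)C[C@H](O[Si](C)(C)C(C)(C)C)[C@@H](C#C)C(=O)[C@H]1C(C)=C | intermediate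
16 | 10β-(hydroxymethyl)-10α-vinyl-5β-isopropenyl-7β-ethynyl-8α-(tert-butyldimethylsilyloxy)cyclohexan-6α-ol | C=C[C@]1(CO)C[C@H](O[Si](C)(C)C(C)(C)C)[C@@H](C#C)[C@H](O)[C@H]1C(C)=C | intermediate
17 | 10β-(acetoxymethyl)-10α-vinyl-5β-isopropenyl-7β-ethynyl-8α-(tert-butyldimethylsilyloxy)cyclohexan-6α-ol | C=C[C@]1(COC(C)=O)C[C@H](O[Si](C)(C)C(C)(C)C)[C@@H](C#C)[C@H](O)[C@H]1C(C)=C | intermediate
18 | 14-acetoxy-8α-(tert-butyldimethylsilyloxy)elema-1,3,11(13)-trien-12,6α-olide | C=C[C@]1(COC(C)=O)C[C@H](O[Si](C)(C)C(C)(C)C)[C@H]2C(=C)C(=O)O[C@@H]2[C@H]1C(C)=C | intermediate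
19 | 14-acetoxy-8α-hydroxyelema-1,3,11(13)-trien-12,6α-olide | C=C[C@]1(COC(C)=O)C[C@H](O)[C@H]2C(=C)C(=O)O[C@@H]2[C@H]1C(C)=C | intermediate
20 | ethyl 2-(hydroxymethyl)acrylate | C=C(CO)C(=O)OCC | starting material
21 | ethyl 2-[(tert-butyldimethylsilyloxy)methyl]acrylate | C=C(CO[Si](C)(C)C(C)(C)C)C(=O)OCC | intermediate
22 | 2-[(tert-butyldimethylsilyloxy)methyl]acrylic acid | C=C(CO[Si](C)(C)C(C)(C)C)C(=O)O | intermediate
23 | 14-acetoxy-8α-{2-[(tert-butyldimethylsilyloxy)methyl]acryloyloxy}elema-1,3,11(13)-trien-12,6α-olide | C=C[C@]1(COC(C)=O)C[C@H](OC(=O)C(=C)CO[Si](C)(C)C(C)(C)C)[C@H]2C(=C)C(=O)O[C@@H]2[C@H]1C(C)=C | intermediate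
24 | 15-hydroxy derivative of 23 | C=C[C@]1(COC(C)=O)C[C@H](OC(=O)C(=C)CO[Si](C)(C)C(C)(C)C)[C@H]2C(=C)C(=O)O[C@@H]2[C@H]1C(=C)CO | intermediate
25 | 15-oxo derivative of 23 | C=C[C@]1(COC(C)=O)C[C@H](OC(=O)C(=C)CO[Si](C)(C)C(C)(C)C)[C@H]2C(=C)C(=O)O[C@@H]2[C@H]1C(=C)C=O | intermediate
26 | (5R,6R,7R,8S,10R)-14-acetoxy-8α-[2-(hydroxymethyl)acryloyloxy]-15-oxoelema-1,3,11(13)-trien-12,6α-olide (CNP0185525.1) | C=C[C@]1(COC(C)=O)C[C@H](OC(=O)C(=C)CO)[C@H]2C(=C)C(=O)O[C@@H]2[C@H]1C(=C)C=O | target

Total step count: 15 (steps 11 and 12 form a two-step side branch).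
Longest linear sequence: 12 steps (step 1 or 2, then steps 3–10 and 13–15).

Steps most likely to fail

Step 3. The relay may stall or lose selectivity in its second stage: the nitronate may attack the dienal iminium ion at the terminal carbon (1,6) instead of the β-carbon, residual (S)-amine may erode face control at C5, the amine-bound adduct may fail to cyclise, or C8 may epimerise during the long exposure to amine. Fallback: the assembly is taken apart. It sets out from 9, made from 8 and 4 with the (S)-amine alone and purified so that no (S)-amine is carried on. Compound 9 and dienal 7 are joined with the (R)-amine and 4-nitrophenol at −20 °C, and the product is worked up as the open-chain dialdehyde (2R,3S,4R,5R)-2-(tert-butyldimethylsilyloxy)-4-nitro-5-(prop-1-en-2-yl)-3-[(trimethylsilyl)ethynyl]heptanedial F1. F1 is then closed in a separate aldol condensation with dibenzylammonium trifluoroacetate in toluene, which comes back to the route at 10.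

Step 7. Hydride may arrive from outside on the α-face faster than it is delivered from the C14 oxygen, giving the axial C6 alcohol, or the bridged hemiketal between the C14 hydroxyl and C6 may be reduced to a cyclic ether. Fallback: kinetic control is given up for thermodynamic control. The route sets out from 15, which NaBH4 in MeOH at 0 °C should reduce mainly by equatorial attack to the C6 epimer of 16, 10β-(hydroxymethyl)-10α-vinyl-5β-isopropenyl-7β-ethynyl-8α-(tert-butyldimethylsilyloxy)cyclohexan-6β-ol F3. F3 is then equilibrated at the carbinol carbon with Al(Oi-Pr)3 and a little acetone in i-PrOH at reflux (Meerwein–Ponndorf–Verley/Oppenauer redox equilibration). The axial hydroxyl of F3 is syn-axial to C14 and should drain into the equatorial alcohol, which comes back to the route at 16.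

Step 4. The secondary thionium ion may be captured slowly by the hindered tetrasubstituted enol silane, the face selectivity at C10 may be poor, or the rhodium hydride may hydrosilylate the silylalkyne in competition with the enal. Fallback: the two-carbon unit is brought in by an aldol addition and the alkene is made by reductive elimination instead of pyrolysis. The route sets out from 11 (made with Et3SiH and RhCl(PPh3)3 as before). A BF3·OEt2-promoted Mukaiyama aldol addition to (phenylselanyl)acetaldehyde at −78 °C gives the β-hydroxy selenide 10β-formyl-10α-[1-hydroxy-2-(phenylselanyl)ethyl]-5β-isopropenyl-6α-nitro-7β-[(trimethylsilyl)ethynyl]-8α-(tert-butyldimethylsilyloxy)cyclohexane F2. Treatment of F2 with MsCl and Et3N in CH2Cl2 at −20 °C removes the hydroxyl and selanyl groups together and gives the vinyl group. This comes back to the route at 14 and bypasses 12 and 13.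

Further compounds

F1 | step 3 | (2R,3S,4R,5R)-2-(tert-butyldimethylsilyloxy)-4-nitro-5-(prop-1-en-2-yl)-3-[(trimethylsilyl)ethynyl]heptanedial | O=C[C@H](O[Si](C)(C)C(C)(C)C)[C@@H](C#C[Si](C)(C)C)[C@H]([N+](=O)[O-])[C@H](CC=O)C(C)=C
F2 | step 4 | 10β-formyl-10α-[1-hydroxy-2-(phenylselanyl)ethyl]-5β-isopropenyl-6α-nitro-7β-[(trimethylsilyl)ethynyl]-8α-(tert-butyldimethylsilyloxy)cyclohexane (epimers at the carbinol carbon) | OC(C[Se]c1ccccc1)[C@]1(C=O)C[C@H](O[Si](C)(C)C(C)(C)C)[C@@H](C#C[Si](C)(C)C)[C@H]([N+](=O)[O-])[C@H]1C(C)=C
F3 | step 7 | 10β-(hydroxymethyl)-10α-vinyl-5β-isopropenyl-7β-ethynyl-8α-(tert-butyldimethylsilyloxy)cyclohexan-6β-ol | C=C[C@]1(CO)C[C@H](O[Si](C)(C)C(C)(C)C)[C@@H](C#C)[C@@H](O)[C@H]1C(C)=C
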